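The pitfall in this flask was to multiply a charge by a yield and call the product target in solution, since the tables count target together with its solid product.

in all of them: gas 3.9 mM (held)

| charge | solid substrate | remark | time |
|---|---|---|---|
| ash | 0.072 M | run made earlier |  |
| birch | 0.31 M | run made earlier |  |
| east | 0.050 M |  | 2.0 min |
| south | 0.10 M |  | 2.0 min |
| north-east | 0.20 M |  | 2.0 min |

| run | time / s | target / % | solid substrate / % |
|---|---|---|---|
| ash | 10.0 | 28.6 | 15.5 |
| ash | 12.0 | 35.9 | 4.2 |
| ash | 15.0 | 46.1 | 0.2 |
| ash | 25.0 | 66.2 | 0.4 |
| ash | 40.0 | 74.5 | 0 |
| ash | 60.0 | 75.9 | 0 |
| birch | 10.0 | 6.5 | 80.3 |
| birch | 12.0 | 8.4 | 78.2 |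
| birch | 15.0 | 10.7 | 73.5 |
| birch | 25.0 | 18.9 | 61.2 |
| birch | 40.0 | 31.9 | 42.0 |
| birch | 60.0 | 47.8 | 15.7 |

(scatter of a reading: 0.3 percentage points)

- percentages count the solid substrate that a species holds: one side product counts as two
- target is meant together with its solid product
- solid, in amounts per volume of the solution: solid substrate, solid product
- at the start none of reagent is dissolved
- the numbers in the tables scatter with a standard deviation of 0.3 percentage points
- steps under discussion: solid substrate <-> dissolved substrate; dissolved substrate + reagent -> target; dissolved substrate + target -> side product; solid product <-> target; gas <-> reagent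
- at the start none of the solid substrate is in solution
- the concentration of target that is asked is that of its free form alone
- "hardly changes" means that all values lie within two and a half points (for a concentration: within two and a half percent of the largest)

* [target] (only what is free in solution) at the end for east, south, north-east, in this order
* how that number moves from the first to the last of them (rises all the way / hardly changes / falls, then rises / rises, then falls / falls all the way)

1. The bench rule I started from was charge times yield. The ash run reached 75.9% target by 60.0 s, and 2.0 min is twice that time, so I assumed each flask finished at the end.

2. The rule stopped at the birch run. From 15.0 s to 40.0 s target rose from 10.7% to 31.9%, yet what was neither target nor solid substrate grew at 0.246 min⁻¹, then 0.248 min⁻¹, as fractions of the charge. That remainder holds the side product and the dissolved substrate, and the step to side product consumes free target, so from the steady growth I read free target as stopped near the total at 15.0 s. This gave a solubility limit of 0.0332 M, a reading.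

3. For east this gave 66.3% of the charge as room, the fraction of a charge that fits as free target. South had 33.2% and north-east 16.6%.

4. The border is yield over room, with crystals above one. Taking the yield of ash for all three, I got 1.14 for east, 2.29 for south and 4.57 for north-east. East crossed narrowly, so I committed to 0.0332 M three times.

The forecast gave 0.034 M, 0.034 M, 0.034 M and hardly changes, holding that “free target equals its solubility each time”, slightly above my reading.

The flask gives 0.0390 M, 0.0390 M, 0.0390 M: hardly changes.

    solid substrate ⇌ dissolved substrate, rate k1*(cs1 - [dissolved substrate]) while solid is left; crystals form when [dissolved substrate] > cs1 (solubility = 0.0690 M, k = 0.141 s⁻¹)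
    dissolved substrate + reagent → target (k = 26.1 M⁻¹ s⁻¹)
    dissolved substrate + target → side product (k = 0.452 M⁻¹ s⁻¹)
    solid product ⇌ target, rate k4*(cs4 - [target]) while solid is left; crystals form when [target] > cs4 (solubility = 39.0 mM, k = 3.66 s⁻¹)
    gas ⇌ reagent, rate k5*(csat - [reagent]) (kL = 3.79 s⁻¹)

In east, dissolution of the solid substrate had half its turnover up to the end behind it by 0.0520 min and uptake of gas by 0.170 min, and at 1.00 min target stood at 81.1%, solid product counted in, of which 3.06% was solid product, with side product at 18.8%. East ended with target at 81.2% of its charge against a room of 66.3%, and 3.19% as solid product. South ended with target at 72.6% against 33.2%, and 33.6% as solid product. North-east ended with target at 67.9% against 16.6%, and 48.4% as solid product.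

The earlier runs and the new flask come from a simulation with made-up constants.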